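**Retrosynthetic overview**
1. Calycopterin (12) ⇐ its 5‑O‑methyl‑4'‑O‑benzyl ether 11; one BCl3 operation frees both phenols at the end.
2. 11 ⇐ C2–C1' bond: the chromone 8 is metalated at C2 (normally the electrophilic β‑carbon of the enone, here a β‑acylvinyl anion, a homoenolate‑type d3 donor) and coupled with the electrophilic aryl iodide 9.
3. Chromone 8 ⇐ 2‑hydroxy‑ω‑methoxyacetophenone 6 plus a C1 unit (DMF‑DMA).
4. 6 ⇐ pentamethoxybenzene 3 + methoxyacetyl chloride 4 (Friedel–Crafts with ortho‑demethylation); 3 ⇐ 1,2,3‑trimethoxybenzene 1 (dibromination, Cu methoxylation).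
5. Ring order: A ring (from 1) → pyranone C ring (step 4) → B ring attached last (step 5).

Assumption: calycopterin is a planar, achiral flavone with no stereocentre, so the SMILES defines it fully and no stereocontrol is required.

**Route**

Step 1
Reactants: 1 1,2,3-trimethoxybenzene
Product: 2 1,5-dibromo-2,3,4-trimethoxybenzene
Conditions: NBS (2.1 equiv), MeCN, 0 °C → rt
Reagents that add atoms: N-bromosuccinimide, O=C1CCC(=O)N1Br
Why: Electrophilic aromatic bromination; C4 and C6 are each ortho/para to two methoxy donors whereas C5 is only para to the twisted central OMe, so two equivalents give the 4,6‑dibromide.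

Step 2
Reactants: 2 1,5-dibromo-2,3,4-trimethoxybenzene
Product: 3 pentamethoxybenzene
Conditions: NaOMe (8 equiv, 25% in MeOH), CuBr (0.3 equiv), DMF, 110 °C
Reagents that add atoms: sodium methoxide, [Na+].[O-]C
Why: Copper‑catalysed Ullmann‑type methoxylation replaces both aryl C–Br bonds by C–OMe, a standard entry to polymethoxyarenes.

Step 3
Reactants: 3 pentamethoxybenzene; 4 methoxyacetyl chloride
Product: 6 1-(2-hydroxy-3,4,5,6-tetramethoxyphenyl)-2-methoxyethan-1-one, via pentamethoxyphenyl ketone 5 (not isolated)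
Conditions: AlCl3 (2.2 equiv), CH2Cl2, 0 °C → rt; aq. HCl
Reagents that add atoms: none
Why: Friedel–Crafts acylation at the only free position of a very electron‑rich arene, followed by AlCl3 chelation‑controlled cleavage of one methoxy group ortho to the new ketone (the two ortho groups are equivalent by symmetry).

Step 4
Reactants: 6 1-(2-hydroxy-3,4,5,6-tetramethoxyphenyl)-2-methoxyethan-1-one
Product: 8 3,5,6,7,8-pentamethoxy-4H-chromen-4-one, via enaminone 7 (not isolated)
Conditions: Me2NCH(OMe)2 (3 equiv), PhMe, 100 °C; concentrate; then AcOH, 80 °C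
Reagents that add atoms: N,N-dimethylformamide dimethyl acetal, COC(OC)N(C)C
Why: Aminomethylenation of the activated CH2 gives the enaminone, and acid‑promoted intramolecular oxa‑Michael addition with loss of dimethylamine closes the pyranone (enaminone chromone synthesis).

Step 5
Reactants: 8 3,5,6,7,8-pentamethoxy-4H-chromen-4-one; 9 1-(benzyloxy)-4-iodobenzene
Product: 11 2-[4-(benzyloxy)phenyl]-3,5,6,7,8-pentamethoxy-4H-chromen-4-one, via chromon-2-ylzinc chloride 10 (not isolated)
Conditions: TMPZnCl·LiCl (1.3 equiv), THF, 25 °C; then 9 (1.1 equiv), Pd(dba)2 (3 mol %), P(2-furyl)3 (6 mol %), 50 °C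
Reagents that add atoms: none
Why: Directed zincation with the hindered amide base removes the only ring C–H (C2, flanked by O1 and the 3‑OMe), turning the normally electrophilic enone β‑carbon into a β‑acylvinyl anion (homoenolate‑type d3 donor) that is joined to the electrophilic ipso carbon of the aryl iodide by Negishi cross‑coupling.

Step 6
Reactants: 11 2-[4-(benzyloxy)phenyl]-3,5,6,7,8-pentamethoxy-4H-chromen-4-one
Product: 12 calycopterin (5-hydroxy-2-(4-hydroxyphenyl)-3,6,7,8-tetramethoxy-4H-chromen-4-one)
Conditions: BCl3 (4 equiv), C6HMe5 (3 equiv), CH2Cl2, −78 → 0 °C; then MeOH, aq. HCl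
Reagents that add atoms: none
Why: Lewis‑acid ether cleavage in which BCl3 removes the benzyl group (benzyl cation trapped by pentamethylbenzene) and, through the six‑membered O–B–O chelate with the C4 carbonyl, only the peri 5‑OMe, leaving the 3‑, 6‑, 7‑ and 8‑OMe groups intact.

**Compound list**
1 | 1,2,3-trimethoxybenzene | COc1cccc(OC)c1OC | starting material
2 | 1,5-dibromo-2,3,4-trimethoxybenzene | COc1c(Br)cc(Br)c(OC)c1OC | intermediate
3 | pentamethoxybenzene | COc1cc(OC)c(OC)c(OC)c1OC | intermediate
4 | methoxyacetyl chloride | COCC(=O)Cl | starting material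
5 | 2-methoxy-1-(pentamethoxyphenyl)ethan-1-one (not isolated) | COCC(=O)c1c(OC)c(OC)c(OC)c(OC)c1OC | intermediate
6 | 1-(2-hydroxy-3,4,5,6-tetramethoxyphenyl)-2-methoxyethan-1-one | COCC(=O)c1c(O)c(OC)c(OC)c(OC)c1OC | intermediate
7 | (Z)-3-(dimethylamino)-1-(2-hydroxy-3,4,5,6-tetramethoxyphenyl)-2-methoxyprop-2-en-1-one (not isolated; geometry is lost on cyclisation) | CO/C(=C\N(C)C)C(=O)c1c(O)c(OC)c(OC)c(OC)c1OC | intermediate
8 | 3,5,6,7,8-pentamethoxy-4H-chromen-4-one | COc1coc2c(OC)c(OC)c(OC)c(OC)c2c1=O | intermediate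
9 | 1-(benzyloxy)-4-iodobenzene | Ic1ccc(OCc2ccccc2)cc1 | starting material
10 | chloro(3,5,6,7,8-pentamethoxy-4-oxo-4H-chromen-2-yl)zinc (LiCl complex, not isolated) | COc1c([Zn]Cl)oc2c(OC)c(OC)c(OC)c(OC)c2c1=O | intermediate
11 | 2-[4-(benzyloxy)phenyl]-3,5,6,7,8-pentamethoxy-4H-chromen-4-one | COc1c(-c2ccc(OCc3ccccc3)cc2)oc2c(OC)c(OC)c(OC)c(OC)c2c1=O | intermediate
12 | calycopterin, 5-hydroxy-2-(4-hydroxyphenyl)-3,6,7,8-tetramethoxy-4H-chromen-4-one | COc1c(OC)c(O)c2c(=O)c(OC)c(-c3ccc(O)cc3)oc2c1OC | target

**Totals**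
Total step count: 6. Longest linear sequence: 6 (1 → 2 → 3 → 6 → 8 → 11 → 12; 4 and 9 are bought).

**Steps most likely to fail, with fallbacks**

Step 5 (C2 zincation and Negishi coupling). The zinc amide may deprotonate C2 too slowly, or the electron‑rich iodide may couple sluggishly. The fallback sets out from 8 and comes back at 11. Compound 8 is magnesiated with the stronger base TMPMgCl·LiCl (THF, −40 °C) to the chromon-2-ylmagnesium chloride F1, which is quenched with Bu3SnCl to give the isolable 2-(tributylstannyl)-3,5,6,7,8-pentamethoxy-4H-chromen-4-one F2. After purification, F2 undergoes Stille coupling with 9 (Pd(PPh3)4, CuI, DMF, 80 °C) to give 11. The chromone C2 remains the nucleophilic partner, but the coupling runs on a purified, storable organometallic.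

Step 6 (one‑pot double unmasking). The risks are partial loss of the 3‑OMe group and benzylation of the electron‑rich rings. The fallback sets out from 11 and comes back at 12. Hydrogenolysis (H2, 1 atm, Pd/C, EtOAc/MeOH) removes the benzyl group without any cation and gives 2-(4-hydroxyphenyl)-3,5,6,7,8-pentamethoxy-4H-chromen-4-one F3. The 5‑OMe is then cleaved on its own with AlCl3 in MeCN (rt → 50 °C), a milder chelation‑controlled demethylation, to give 12.

Step 3 (Friedel–Crafts acylation with mono‑demethylation). The risks are over‑demethylation, attack on the side‑chain OMe, or poor conversion at the hindered position. The fallback sets out from 3 and comes back at 6. Compound 3 is lithiated at its single ring C–H, which lies between two OMe groups (n‑BuLi, TMEDA, THF, 0 °C), to give pentamethoxyphenyllithium F4. Acylation with N,2-dimethoxy-N-methylacetamide gives ketone 5, here isolated. One ortho methyl ether is then removed with BCl3 (1.1 equiv, CH2Cl2, −78 → 0 °C) to give 6.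

**Further compounds**
F1 | step 5 | chloro(3,5,6,7,8-pentamethoxy-4-oxo-4H-chromen-2-yl)magnesium | COc1c([Mg]Cl)oc2c(OC)c(OC)c(OC)c(OC)c2c1=O
F2 | step 5 | 2-(tributylstannyl)-3,5,6,7,8-pentamethoxy-4H-chromen-4-one | CCCC[Sn](CCCC)(CCCC)c1oc2c(OC)c(OC)c(OC)c(OC)c2c(=O)c1OC
F3 | step 6 | 2-(4-hydroxyphenyl)-3,5,6,7,8-pentamethoxy-4H-chromen-4-one | COc1c(-c2ccc(O)cc2)oc2c(OC)c(OC)c(OC)c(OC)c2c1=O
F4 | step 3 | pentamethoxyphenyllithium | [Li]c1c(OC)c(OC)c(OC)c(OC)c1OC
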